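The data were generated by integration for an exercise; noise was put on by code.

Saturday's run still had 29.3% of its substrate left at 80.0 s, yet over its last stretch product grew at 0.939 of its rate during the first 30.0 s. So in Saturday's run the rate follows the substrate weakly, and we choose to compare the two runs at one time instead of at one conversion.

| flask | substrate | free catalyst | remark |
|---|---|---|---|
| Sunday's | 0.010 M | 0.13 mol% | run made earlier |
| Saturday's | 0.010 M | 0.3 mol% | run made earlier |
| flask | 0.010 M | 0.2 mol% |  |

- Sunday's (time / s: product / %, substrate / %): 10.0: 3.5, 96.4; 20.0: 10.9, 91.0; 30.0: 13.6, 85.6; 40.0: 20.2, 80.3; 50.0: 25.6, 77.7; 60.0: 30.4, 71.5; 80.0: 38.8, 61.0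
- Saturday's (time / s: product / %, substrate / %): 10.0: 10.2, 91.2; 12.0: 10.8, 90.2; 20.0: 16.8, 81.8; 30.0: 27.8, 73.8; 50.0: 44.8, 56.8; 80.0: 70.9, 29.3

(readings scatter by 1 percentage point)

1. apparent order in free catalyst when 10% of the substrate are converted (percent change of the rate of making product for one percent more free catalyst charged)



We fold the readings into one number: the logarithm of the ratio of product in the two runs at 80.0 s, over the logarithm of the ratio of their loadings. This gives 0.721, the catalyst exponent n, the percent of rate gained for one percent more loading. Below one, added catalyst earns less than its proportional share. The geometric mean of the two loadings is 0.987 of the flask's loading, so this average exponent belongs near the flask.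

Was one number enough? The readings at 50.0 s give 0.669, and the scatter of the readings gives that value a standard deviation of 0.0538, so the readings do not separate the two. We commit to n.

The forecast gives 0.72, “clearly below first order”, and the flask gives 0.73.

    2 catalyst intermediate B ⇌ resting dimer, settled at all times (K = 46000 M⁻¹)
    substrate + free catalyst → catalyst intermediate A (k = 6700 M⁻¹ s⁻¹)
    catalyst intermediate B → free catalyst + product (k = 7.40 s⁻¹)
    catalyst intermediate A → catalyst intermediate B (k = 26.0 s⁻¹)

Per form of catalyst in the flask, catalyst intermediate B turns over at 440 min⁻¹, slower than catalyst intermediate A at 1600 min⁻¹ and free catalyst at 4000 min⁻¹ with substrate as charged, and the rate moves 0.87 percent per percent on this rate-limiting step. At 0.247 min, with 10% converted, the flask holds 5.50% of its catalyst as free catalyst and 36.9% as resting dimer, a form outside the working round, and for a rate that follows catalyst intermediate B the reciprocal of n less one, read from the earlier runs, estimates the share of that dimer at 38.7%.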